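**Remarks on the chemistry (assumptions).**
- Elemane numbers are used for the core: C10 is the quaternary carbon (C14 methyl, C1=C2 vinyl), C9 the methylene, C8 the acyloxy carbon, C7, C6 the lactone carbinol, C5 bears C4(=C3H2)–C15H2OH, C11 bears the C13 methyl, C12 is the lactone carbonyl. The acyl chain is C1′–C4′.
- The antipode of the imidazolinium sulfonate ligand in step 7 is chosen so that 12 has the (R) configuration at C10; the sense is to be confirmed on 12 before scale-up.
- Methyl 2-[(4S)-2,2-dimethyl-1,3-dioxolan-4-yl]acetate (29), the acetonide ester derived from (S)-malic acid, is taken as a commercial chiral-pool material.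
- The Z-alkenyl unit C5=C4(C3)C15 has a branched four-carbon skeleton, so it is drawn from prop-2-yn-1-ol by carbomagnesiation; a linear butynol cannot supply it.

## The problem

Target 36 is an elemanolide: a cyclohexane (C5–C10) with a trans-fused α-methyl-γ-lactone across C6–C7, a quaternary C10 carrying methyl and vinyl, a 3-hydroxyprop-1-en-2-yl group on C5, and at O8 the ester of (S)-3,4-dihydroxy-2-methylidenebutanoic acid. Six stereocentres sit on the ring and lactone (C5, C6, C7, C8, C10, C11) and one in the acyl chain (C3′). In the chair all substituents on C5–C8 and the C10 vinyl are equatorial and only the C14 methyl is axial, so a ring closure through a chair can deliver C5 and C6 once C7, C8 and C10 are in place. C11 and C3′ cannot be controlled from the ring and must be imported; C10 is an acyclic all-carbon quaternary centre and needs a catalyst. The acyl chain is the most fragile part: it is a Michael acceptor, and under base its 4′-hydroxyl attacks the ester and expels the ring alcohol, so it must come last and be unveiled under acid. O6 and O8 are both γ to C12, so the lactone can close either way unless O8 is masked whenever C12 is an ester. Three alkenes rule out hydrogenation and ozonolysis, and C8–OH must be told apart from the primary allylic C15–OH. The enabling feature is the trans C6(O)–C5 pair with C5 bearing C4(=C3H2)C15: O6–C6–C5–C4=C3 is a homoallylic alcohol, the retron of a carbonyl-ene reaction between a C6 aldehyde and a C5=C4 trisubstituted alkene whose C3 methyl gives up the hydrogen.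

## Retrosynthesis

**O8–C1′ ester and unveiling (36 ⇐ 35 ⇐ 28 + 33).** The acyl chain is cut off first because it would not survive hydride, thiolate or aluminium reagents used earlier. This leaves hydroxy lactone 28 with one free hydroxyl and the acetonide acid 33. The forward step must acylate a hindered secondary alcohol with an α-branched acrylic acid, and the final deprotection must stay acidic.

**O6–C12 lactone (28 ⇐ 27 ⇐ 26).** The lactone is opened to the monocyclic hydroxy ester 26. Closing it while O8 is still a triethylsilyl ether removes the 8,12-olide as a competitor; the alternative of closing with both hydroxyls free would give no control. The triethylsilyl group must then be removed in the presence of the primary tert-butyldimethylsilyl ether at C15.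

**C5–C6, the key cut (26 ⇐ 25).** The retro-ene opens the cyclohexane to acyclic aldehyde 25 and removes two stereocentres. Cutting C5–C6 is preferred to C6–C7 or C5–C10 because it leaves C7, C8, C10 and C11 to be set by reliable acyclic methods. The forward reaction must give the 5,6-trans product and take the hydrogen from the C3 methyl, which requires the Z alkene (the methyl trans to C10).

**C6 oxidation level and the C7–C8 bond (25 ⇐ 24 ⇐ 23 ⇐ 22 ⇐ 20 + 14).** The aldehyde is traced through thioester 24 to the silylated aldol adduct 23 and the aldol 22. A primary alcohol at C6 is avoided because it would lactonise onto C12. The C7–C8 bond is an aldol bond; the required relationship is syn along C6–C7–C8–C9, which an oxazolidinone boron enolate gives with auxiliary control. This splits the chain into imide 20 (C6, C7, C11–C13) and aldehyde 14 (C8–C10, C1–C5, C14, C15). The forward aldol must override the adjacent C11 centre and must be silylated at once, before O8 can attack C12.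

**The succinate unit (20 ⇐ 19 ⇐ 16 + 17 ⇐ 15).** C11 comes from (R)-2-methylsuccinic acid 15. Its anhydride 16 is opened by the lithium salt 18 of auxiliary 17 at the less hindered carbonyl, which puts the auxiliary on C6 and leaves the C12 acid of 19 for methylation. This is the regiochemistry that simple alcoholysis would not give.

**C10 (14 ⇐ 13 ⇐ 12 ⇐ 6 + 11).** The quaternary carbon with its vinyl group is the retron of an SN2′ allylic substitution: E allylic phosphate 6 supplies C8–C10, C14, C1 and C2, and Z-alkenylboronate 11 supplies C5, C4, C3 and C15. A Claisen route would give the same carbon but racemic, since the allylic alcohol would be primary. The forward step needs SN2′ selectivity and face control from a chiral copper catalyst, with a hindered nucleophile.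

**The two C4 building blocks (6 ⇐ 5 ⇐ 2 ⇐ 1; 11 ⇐ 10 ⇐ 9 ⇐ 7).** Phosphate 6 comes from but-3-yn-1-ol 1 by protection to 2, methylalumination and hydroxymethylation to E alcohol 5. Boronate 11 comes from prop-2-yn-1-ol 7 by anti-carbomagnesiation and iodinolysis to Z iodide 9, silylation to 10 and borylation. Both alkene geometries are fixed by the addition mechanisms.

**The acyl chain (33 ⇐ 32 ⇐ 30 ⇐ 29).** Acid 33 is the α-methylenated form of pool ester 29; the methylene carbon is added by a Mannich reaction to 30 and elimination to 32. The forward step must keep the β-alkoxy enolate cold.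

## Roads not taken

**Alternative 1:** lactone-tethered intramolecular Diels–Alder. The cut removes C5–C10 and C8–C9. The achiral trienyl methacrylate A1 would cyclise on heating or with Al(OC6H3-2,6-Ph2)3 to the trans-fused bicyclic δ-lactone A2, whose tether later opens to C1 (the future vinyl) and the C15 oxygen.
- Merits: two C–C bonds, two rings and the quaternary C10 with C5 trans to it in one step, with C15 already oxygenated. In building C10 it is shorter and needs no hindered organometallic coupling; in this respect it is better than the chosen plan.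
- Weak points: A1 is achiral and the promoter is achiral, so A2 is racemic unless a chiral Lewis acid is found for a sluggish ester-tethered cycloaddition. A2 also has the wrong oxidation pattern: C7 is an enol ether carbon but must carry C11, while C6 and C8 carry no oxygen. C6, C7, C8 and C11 would all have to be set on the ring by substrate control.
- Comparison: the chosen plan pays for C10 with a demanding catalytic step, but then takes C11 from the pool, C7 and C8 from an aldol, and leaves only C5 and C6 to the ring closure.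

**Alternative 2:** cyclobutene ethenolysis. The vicinal alkenyl pair is traced to the cyclobutene of the cis-fused bicyclo[4.2.0]oct-7-en-2-one A3. With ethylene and the second-generation Grubbs catalyst RuCl2(=CHPh)(PCy3)(H2IMes), the strained C1=C4 bond would be exchanged for C1=C2 and C4=C3 to give cyclohexanone A4; no ring closes.
- Merits: the C5/C10 pair including the quaternary carbon comes from a [2+2] cycloaddition, and strain-driven ring opening is dependable. For C10 this is more robust than the SN2′ coupling of the chosen plan.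
- Weak points: the cis ring fusion puts the C5 alkenyl group cis to the vinyl group in A4, whereas the target has them trans, so C5 must be epimerised through the C6 ketone. The C8 silyloxy group of A4 is epimeric to the target and must be inverted. C7 must be alkylated between the ketone and a β-silyloxy carbon, where elimination threatens, and C11 would be set without a control element. Absolute configuration needs an enantioselective photocycloaddition or a resolution.
- Comparison: the chosen plan fixes every centre other than C5 and C6 before cyclisation and needs no epimerisation or inversion.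

**Alternative 3:** samarium ketyl–olefin cyclisation. The cut removes C6–C7 and O6–C12. Aldehyde enoate A5 would be reduced by SmI2 (divalent samarium, THF, t-BuOH) to a ketyl that adds 6-exo to C7 of the enoate; the samarium alkoxide then closes the lactone to give A6, which is identical with compound 27 of the chosen route.
- Merits: ring and lactone form in one step and the route arrives at 27 directly. At the ring-forming stage it is more step-economic than the chosen plan, which needs the ene reaction and a separate lactonisation.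
- Weak points: A5 carries C5 as a tertiary centre α to the aldehyde and β,γ to an alkene, next to the quaternary C10. This centre is prone to epimerisation and conjugation, and the C5/C10 pair would have to be made in acyclic form with no obvious reliable method. C11 would arise by protonation of a samarium enolate, without control.
- Comparison: the chosen plan sets C11 from the pool and creates C5 only in the cyclisation, so it never carries C5 as a labile centre.

Key step: step 17

## Route

Step 1
Reactants: 1 but-3-yn-1-ol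
Product: 2 1-[(but-3-yn-1-yloxy)methyl]-4-methoxybenzene
Conditions: NaH, 4-methoxybenzyl chloride, n-Bu4NI (cat.), THF–DMF, 0 → 23 °C
Reagents that add atoms: 4-methoxybenzyl chloride COc1ccc(CCl)cc1
Why: Williamson etherification of the sodium alkoxide; the alkyne C–H is far less acidic than the hydroxyl and is not touched.

Step 2
Reactants: 2 1-[(but-3-yn-1-yloxy)methyl]-4-methoxybenzene
Product: 5 (2E)-5-[(4-methoxyphenyl)methoxy]-3-methylpent-2-en-1-ol, via alkenyldimethylalane 3 (not isolated), via lithium alkenylalanate 4 (not isolated)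
Conditions: Me3Al, Cp2ZrCl2 (0.2 equiv), CH2Cl2, 0 → 23 °C; n-BuLi, THF, −78 °C; (CH2O)n, −78 → 23 °C; aq. potassium sodium tartrate
Reagents that add atoms: trimethylaluminium C[Al](C)C; formaldehyde (as paraformaldehyde) C=O
Why: Zirconium-catalysed methylalumination of a terminal alkyne (Negishi carboalumination) adds methyl and aluminium syn with aluminium at the terminus, which fixes the E geometry; the alanate is hydroxymethylated with retention.

Step 3
Reactants: 5 (2E)-5-[(4-methoxyphenyl)methoxy]-3-methylpent-2-en-1-ol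
Product: 6 diethyl (2E)-5-[(4-methoxyphenyl)methoxy]-3-methylpent-2-en-1-yl phosphate
Conditions: (EtO)2P(O)Cl, Et3N, DMAP (cat.), CH2Cl2, 0 °C
Reagents that add atoms: diethyl chlorophosphate CCOP(=O)(Cl)OCC
Why: O-phosphorylation of a primary allylic alcohol gives the leaving group needed for copper-catalysed SN2′ substitution; the alkene geometry is not affected.

Step 4
Reactants: 7 prop-2-yn-1-ol
Product: 9 (2Z)-3-iodo-2-methylprop-2-en-1-ol, via cyclic alkenylmagnesium alkoxide 8 (not isolated)
Conditions: MeMgBr (2.5 equiv), CuI (10 mol%), Et2O, −10 → 23 °C; I2, THF, −78 → 0 °C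
Reagents that add atoms: methylmagnesium bromide C[Mg]Br; iodine II
Why: Copper-catalysed carbomagnesiation of a propargylic magnesium alkoxide is anti and regioselective (methyl to C2, magnesium to C3, held by the alkoxide in a five-membered ring); iodinolysis with retention gives the Z iodide with iodine cis to the hydroxymethyl group.

Step 5
Reactants: 9 (2Z)-3-iodo-2-methylprop-2-en-1-ol
Product: 10 tert-butyl{[(2Z)-3-iodo-2-methylprop-2-en-1-yl]oxy}dimethylsilane
Conditions: TBSCl, imidazole, CH2Cl2, 0 → 23 °C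
Reagents that add atoms: tert-butyldimethylsilyl chloride CC(C)(C)[Si](C)(C)Cl
Why: Standard silylation of a primary allylic alcohol; this is the acid-labile C15 protecting group carried to the last step.

Step 6
Reactants: 10 tert-butyl{[(2Z)-3-iodo-2-methylprop-2-en-1-yl]oxy}dimethylsilane
Product: 11 tert-butyldimethyl{[(2Z)-2-methyl-3-(4,4,5,5-tetramethyl-1,3,2-dioxaborolan-2-yl)prop-2-en-1-yl]oxy}silane
Conditions: B2pin2, PdCl2(PPh3)2 (3 mol%), PPh3, KOPh, PhMe, 50 °C
Reagents that add atoms: bis(pinacolato)diboron CC1(C)OB(OC1(C)C)B1OC(C)(C)C(C)(C)O1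
Why: Miyaura borylation of an alkenyl iodide; oxidative addition, transmetalation and reductive elimination all go with retention, so the Z geometry is kept, and the alkenyllithium (prone to 1,4 O-to-C silyl shift) is avoided.

Step 7
Reactants: 6 diethyl (2E)-5-[(4-methoxyphenyl)methoxy]-3-methylpent-2-en-1-yl phosphate; 11 tert-butyldimethyl{[(2Z)-2-methyl-3-(4,4,5,5-tetramethyl-1,3,2-dioxaborolan-2-yl)prop-2-en-1-yl]oxy}silane
Product: 12 tert-butyl{[(2Z,4R)-4-ethenyl-6-[(4-methoxyphenyl)methoxy]-2,4-dimethylhex-2-en-1-yl]oxy}dimethylsilane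
Conditions: CuCl (10 mol%), chiral 4,5-diphenylimidazolinium arenesulfonate (11 mol%), NaOMe (2 equiv), THF, 23 → 50 °C
Reagents that add atoms: none
Why: Copper-catalysed enantioselective allylic substitution with an N-heterocyclic carbene ligand: the methoxide-activated alkenylboronate transfers its alkenyl group to copper with retention, and the alkenylcopper adds SN2′ to the E-trisubstituted phosphate, creating the quaternary C10 and the vinyl group. The sulfonate-bridged chiral carbene selects the alkene face; the ligand antipode is chosen to give (R).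

Step 8
Reactants: 12 tert-butyl{[(2Z,4R)-4-ethenyl-6-[(4-methoxyphenyl)methoxy]-2,4-dimethylhex-2-en-1-yl]oxy}dimethylsilane
Product: 13 (3R,4Z)-6-[(tert-butyldimethylsilyl)oxy]-3-ethenyl-3,5-dimethylhex-4-en-1-ol
Conditions: DDQ, CH2Cl2–pH 7 buffer (10:1), 0 °C
Reagents that add atoms: none
Why: Oxidative cleavage of the 4-methoxybenzyl ether by benzylic hydride abstraction and hydrolysis; the silyl ether and the skipped diene are inert under buffered conditions.

Step 9
Reactants: 13 (3R,4Z)-6-[(tert-butyldimethylsilyl)oxy]-3-ethenyl-3,5-dimethylhex-4-en-1-ol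
Product: 14 (3R,4Z)-6-[(tert-butyldimethylsilyl)oxy]-3-ethenyl-3,5-dimethylhex-4-enal
Conditions: Dess–Martin periodinane, NaHCO3, CH2Cl2, 0 → 23 °C
Reagents that add atoms: none
Why: Dess–Martin oxidation of a primary alcohol; the β-carbon is quaternary, so no stereocentre can epimerise and no conjugation can occur.

Step 10
Reactants: 15 (2R)-2-methylbutanedioic acid
Product: 16 (3R)-3-methyloxolane-2,5-dione
Conditions: AcCl, reflux; evaporate
Reagents that add atoms: none
Why: Dehydration of a 1,4-diacid to the cyclic anhydride through the mixed anhydride; the stereocentre is not involved.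

Step 11
Reactants: 16 (3R)-3-methyloxolane-2,5-dione; 17 (4S)-4-benzyl-1,3-oxazolidin-2-one
Product: 19 (2R)-4-[(4S)-4-benzyl-2-oxo-1,3-oxazolidin-3-yl]-2-methyl-4-oxobutanoic acid, via lithium oxazolidinide 18 (not isolated)
Conditions: n-BuLi, THF, −78 °C; add to 16, −78 → 0 °C; 1 M HCl
Reagents that add atoms: none
Why: N-acylation of a lithiated oxazolidinone by a cyclic anhydride; the bulky nucleophile attacks the carbonyl next to CH2, remote from the methyl-bearing carbon, which places the auxiliary on C6 and leaves the C12 acid free.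

Step 12
Reactants: 19 (2R)-4-[(4S)-4-benzyl-2-oxo-1,3-oxazolidin-3-yl]-2-methyl-4-oxobutanoic acid
Product: 20 methyl (2R)-4-[(4S)-4-benzyl-2-oxo-1,3-oxazolidin-3-yl]-2-methyl-4-oxobutanoate
Conditions: Me3SiCHN2, PhMe–MeOH (4:1), 0 °C
Reagents that add atoms: (trimethylsilyl)diazomethane C[Si](C)(C)C=[N+]=[N-]
Why: Methyl esterification of a carboxylic acid with a diazoalkane under neutral conditions, so C11 is not at risk.

Step 13
Reactants: 20 methyl (2R)-4-[(4S)-4-benzyl-2-oxo-1,3-oxazolidin-3-yl]-2-methyl-4-oxobutanoate; 14 (3R,4Z)-6-[(tert-butyldimethylsilyl)oxy]-3-ethenyl-3,5-dimethylhex-4-enal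
Product: 22 methyl (2R,3S,4R,6R,7Z)-3-[(4S)-4-benzyl-2-oxo-1,3-oxazolidine-3-carbonyl]-9-[(tert-butyldimethylsilyl)oxy]-6-ethenyl-4-hydroxy-2,6,8-trimethylnon-7-enoate, via Z-dibutylboron enolate 21 (not isolated)
Conditions: Bu2BOTf, i-Pr2NEt, CH2Cl2, −78 → 0 °C; 14, −78 → 0 °C; pH 7 buffer, MeOH, H2O2, 0 °C
Reagents that add atoms: none
Why: Evans syn-aldol reaction: soft enolisation gives only the Z boron enolate of the imide (the methyl ester is not enolised), and the Zimmerman–Traxler chair with the benzyl group shielding one face sets C7 (S) and C8 (R). Auxiliary control is expected to override the adjacent C11 centre and the remote C10.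

Step 14
Reactants: 22 methyl (2R,3S,4R,6R,7Z)-3-[(4S)-4-benzyl-2-oxo-1,3-oxazolidine-3-carbonyl]-9-[(tert-butyldimethylsilyl)oxy]-6-ethenyl-4-hydroxy-2,6,8-trimethylnon-7-enoate
Product: 23 methyl (2R,3S,4R,6R,7Z)-3-[(4S)-4-benzyl-2-oxo-1,3-oxazolidine-3-carbonyl]-9-[(tert-butyldimethylsilyl)oxy]-6-ethenyl-2,6,8-trimethyl-4-[(triethylsilyl)oxy]non-7-enoate
Conditions: Et3SiOTf, 2,6-lutidine, CH2Cl2, −78 °C (on crude 22)
Reagents that add atoms: triethylsilyl trifluoromethanesulfonate CC[Si](CC)(CC)OS(=O)(=O)C(F)(F)F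
Why: Silylation of the secondary alcohol with a silyl triflate is fast at −78 °C; doing it on the crude aldol masks O8 before it can lactonise onto the C12 ester.

Step 15
Reactants: 23 methyl (2R,3S,4R,6R,7Z)-3-[(4S)-4-benzyl-2-oxo-1,3-oxazolidine-3-carbonyl]-9-[(tert-butyldimethylsilyl)oxy]-6-ethenyl-2,6,8-trimethyl-4-[(triethylsilyl)oxy]non-7-enoate
Product: 24 methyl (2R,3S,4R,6R,7Z)-9-[(tert-butyldimethylsilyl)oxy]-6-ethenyl-3-[(ethylsulfanyl)carbonyl]-2,6,8-trimethyl-4-[(triethylsilyl)oxy]non-7-enoate
Conditions: EtSH, n-BuLi, THF, 0 °C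
Reagents that add atoms: ethanethiol CCS
Why: Thiolate cleavage of an N-acyl oxazolidinone at the exocyclic carbonyl; the methyl ester is not exchanged because methoxide is the poorer leaving group, and the weakly basic thiolate does not epimerise C7.

Step 16
Reactants: 24 methyl (2R,3S,4R,6R,7Z)-9-[(tert-butyldimethylsilyl)oxy]-6-ethenyl-3-[(ethylsulfanyl)carbonyl]-2,6,8-trimethyl-4-[(triethylsilyl)oxy]non-7-enoate
Product: 25 methyl (2R,3S,4R,6R,7Z)-9-[(tert-butyldimethylsilyl)oxy]-6-ethenyl-3-formyl-2,6,8-trimethyl-4-[(triethylsilyl)oxy]non-7-enoate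
Conditions: Et3SiH, Pd/CaCO3 (Pb-poisoned, 5 wt% Pd), acetone, 23 °C
Reagents that add atoms: none
Why: Fukuyama reduction: palladium inserts into the C–S bond, the silane delivers hydride and the aldehyde is released under neutral conditions. The methyl ester and silyl ethers are inert, C7 is not epimerised, and the poisoned catalyst spares the vinyl group.

Step 17
Reactants: 25 methyl (2R,3S,4R,6R,7Z)-9-[(tert-butyldimethylsilyl)oxy]-6-ethenyl-3-formyl-2,6,8-trimethyl-4-[(triethylsilyl)oxy]non-7-enoate
Product: 26 methyl (2R)-2-[(1R,2S,3S,4R,6R)-3-{3-[(tert-butyldimethylsilyl)oxy]prop-1-en-2-yl}-4-ethenyl-2-hydroxy-4-methyl-6-[(triethylsilyl)oxy]cyclohexyl]propanoate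
Conditions: Me2AlCl (2.2 equiv), CH2Cl2, −78 → −40 °C; aq. potassium sodium tartrate, −40 °C
Reagents that add atoms: none
Why: Me2AlCl binds the C6 aldehyde anti to C7, and the activated carbonyl carbon is attacked by C5 of the C5=C4 alkene while the oxygen takes a hydrogen from the C3 methyl through a six-membered ene array, concerted but asynchronous; this is the Lewis-acid-promoted type 1 intramolecular carbonyl-ene reaction of a 6-alkenal, the citronellal-to-isopulegol case. The cyclohexane closes by C5–C6 bond formation, 6-exo-trig at the carbonyl, with the ene double bond also exocyclic to the new ring. The two new stereocentres C6 and C5 are set by the chair transition state, whose conformation is fixed by the existing centres: the C7 side chain and the C8 silyloxy group take equatorial sites, which for (R)-C10 puts the vinyl group equatorial and only the C14 methyl axial. In that chair the aluminium-bound oxygen and the alkene terminus C4 are both pseudo-equatorial, which gives the 5,6-trans product with O6 trans to the C7 substituent. With both arms equatorial the oxygen lies beside the C4 substituent that is trans to C10, and the Z geometry places the methyl there and the silyloxymethyl group away from it, so hydrogen transfer gives the C4=C3 methylidene and not a silyl enol ether. The step needs trans selectivity at C5/C6 and regioselective hydrogen transfer; the first is secured by the all-equatorial chair and the anti-bound Lewis acid, the second by the alkene geometry, and the Me–Al bonds scavenge protons so that cationic side paths are held back. The mixture is quenched cold so that hydroxy ester 26 is taken on; any lactone 27 already formed converges in step 18.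

Step 18
Reactants: 26 methyl (2R)-2-[(1R,2S,3S,4R,6R)-3-{3-[(tert-butyldimethylsilyl)oxy]prop-1-en-2-yl}-4-ethenyl-2-hydroxy-4-methyl-6-[(triethylsilyl)oxy]cyclohexyl]propanoate
Product: 27 (3R,3aR,4R,6R,7S,7aS)-7-{3-[(tert-butyldimethylsilyl)oxy]prop-1-en-2-yl}-6-ethenyl-3,6-dimethyl-4-[(triethylsilyl)oxy]hexahydro-1-benzofuran-2(3H)-one
Conditions: PPTS (0.2 equiv), PhMe, 4 Å molecular sieves, 60 °C
Reagents that add atoms: none
Why: Acid-catalysed intramolecular transesterification (γ-lactonisation); O6 is the only free hydroxyl, so only the 6,12-olide can form, and the trans fusion follows from the 6,7-trans relationship. The aprotic medium and sieves keep both silyl ethers intact.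

Step 19
Reactants: 27 (3R,3aR,4R,6R,7S,7aS)-7-{3-[(tert-butyldimethylsilyl)oxy]prop-1-en-2-yl}-6-ethenyl-3,6-dimethyl-4-[(triethylsilyl)oxy]hexahydro-1-benzofuran-2(3H)-one
Product: 28 (3R,3aS,4R,6R,7S,7aS)-7-{3-[(tert-butyldimethylsilyl)oxy]prop-1-en-2-yl}-6-ethenyl-4-hydroxy-3,6-dimethylhexahydro-1-benzofuran-2(3H)-one
Conditions: PPTS (0.3 equiv), MeOH–CH2Cl2 (1:1), 0 → 23 °C
Reagents that add atoms: none
Why: Acid-catalysed methanolysis of a silyl ether; the triethylsilyl ether is intrinsically far more acid-labile than the tert-butyldimethylsilyl ether, so O8 is freed while O15 stays protected.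

Step 20
Reactants: 29 methyl 2-[(4S)-2,2-dimethyl-1,3-dioxolan-4-yl]acetate
Product: 30 methyl 3-(dimethylamino)-2-[(4S)-2,2-dimethyl-1,3-dioxolan-4-yl]propanoate (C2 epimers)
Conditions: LiN(i-Pr)2, THF, −78 °C; CH2=NMe2+ I−, −78 → −20 °C
Reagents that add atoms: dimethylmethyleneiminium iodide C=[N+](C)C.[I-]
Why: Mannich reaction of a lithium ester enolate with a preformed iminium salt; the low temperature keeps the β-alkoxy enolate from opening the dioxolane, and the new C2 centre is removed in the next step.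

Step 21
Reactants: 30 methyl 3-(dimethylamino)-2-[(4S)-2,2-dimethyl-1,3-dioxolan-4-yl]propanoate
Product: 32 methyl 2-[(4S)-2,2-dimethyl-1,3-dioxolan-4-yl]prop-2-enoate, via trimethylammonium iodide 31 (not isolated)
Conditions: MeI, MeOH, 23 °C; DBU, CH2Cl2, 23 °C
Reagents that add atoms: none
Why: Quaternisation and E1cB loss of trimethylamine (α-methylenation of an ester through its Mannich base); the ammonium group is a far better leaving group than the ring alkoxide, and the dioxolane stereocentre has no acidic hydrogen in the product.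

Step 22
Reactants: 32 methyl 2-[(4S)-2,2-dimethyl-1,3-dioxolan-4-yl]prop-2-enoate
Product: 33 2-[(4S)-2,2-dimethyl-1,3-dioxolan-4-yl]prop-2-enoic acid
Conditions: LiOH, THF–H2O (3:1), 0 → 23 °C; aq. NaHSO4 to pH 4, 0 °C
Reagents that add atoms: lithium hydroxide [Li+].[OH-]
Why: Saponification of a methyl ester; acidification is kept mild and cold so that the acetonide survives.

Step 23
Reactants: 33 2-[(4S)-2,2-dimethyl-1,3-dioxolan-4-yl]prop-2-enoic acid; 28 (3R,3aS,4R,6R,7S,7aS)-7-{3-[(tert-butyldimethylsilyl)oxy]prop-1-en-2-yl}-6-ethenyl-4-hydroxy-3,6-dimethylhexahydro-1-benzofuran-2(3H)-one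
Product: 35 (3R,3aS,4R,6R,7S,7aS)-7-{3-[(tert-butyldimethylsilyl)oxy]prop-1-en-2-yl}-6-ethenyl-3,6-dimethyl-2-oxooctahydro-1-benzofuran-4-yl 2-[(4S)-2,2-dimethyl-1,3-dioxolan-4-yl]prop-2-enoate, via mixed trichlorobenzoic anhydride 34 (not isolated)
Conditions: 2,4,6-Cl3C6H2COCl, Et3N, PhMe, 23 °C; 28, DMAP, PhMe, 23 → 40 °C
Reagents that add atoms: none
Why: Yamaguchi esterification: the mixed anhydride is attacked by DMAP at the less hindered acyl group and the acylpyridinium acylates the equatorial C8 hydroxyl, the only free hydroxyl. The acid has no α-hydrogen, so neither ketene formation nor epimerisation can occur.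

Step 24
Reactants: 35 (3R,3aS,4R,6R,7S,7aS)-7-{3-[(tert-butyldimethylsilyl)oxy]prop-1-en-2-yl}-6-ethenyl-3,6-dimethyl-2-oxooctahydro-1-benzofuran-4-yl 2-[(4S)-2,2-dimethyl-1,3-dioxolan-4-yl]prop-2-enoate
Product: 36 (3R,3aS,4R,6R,7S,7aS)-6-ethenyl-7-(3-hydroxyprop-1-en-2-yl)-3,6-dimethyl-2-oxooctahydro-1-benzofuran-4-yl (3S)-3,4-dihydroxy-2-methylidenebutanoate
Conditions: AcOH–THF–H2O (3:1:1), 40 °C
Reagents that add atoms: none
Why: Aqueous acid hydrolyses the terminal acetonide and the primary allylic silyl ether in one operation; the acidic medium avoids the base-induced attack of the 4′-hydroxyl on the ester that would expel the ring alcohol.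

## Compound list

1 | but-3-yn-1-ol | C#CCCO | starting material
2 | 1-[(but-3-yn-1-yloxy)methyl]-4-methoxybenzene | C#CCCOCc1ccc(OC)cc1 | intermediate
3 | [(1E)-4-[(4-methoxyphenyl)methoxy]-2-methylbut-1-en-1-yl]dimethylaluminium | C[Al](C)/C=C(\C)CCOCc1ccc(OC)cc1 | intermediate (not isolated)
4 | lithium butyl[(1E)-4-[(4-methoxyphenyl)methoxy]-2-methylbut-1-en-1-yl]dimethylaluminate | [Li+].CCCC[Al-](C)(C)/C=C(\C)CCOCc1ccc(OC)cc1 | intermediate (not isolated)
5 | (2E)-5-[(4-methoxyphenyl)methoxy]-3-methylpent-2-en-1-ol | OC/C=C(\C)CCOCc1ccc(OC)cc1 | intermediate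
6 | diethyl (2E)-5-[(4-methoxyphenyl)methoxy]-3-methylpent-2-en-1-yl phosphate | CCOP(=O)(OCC)OC/C=C(\C)CCOCc1ccc(OC)cc1 | intermediate
7 | prop-2-yn-1-ol | C#CCO | starting material
8 | 4-methyl-2,5-dihydro-1,2-oxamagnesole (cyclic Z-alkenylmagnesium alkoxide) | CC1=C[Mg]OC1 | intermediate (not isolated)
9 | (2Z)-3-iodo-2-methylprop-2-en-1-ol | OC/C(C)=C\I | intermediate
10 | tert-butyl{[(2Z)-3-iodo-2-methylprop-2-en-1-yl]oxy}dimethylsilane | CC(C)(C)[Si](C)(C)OC/C(C)=C\I | intermediate
11 | tert-butyldimethyl{[(2Z)-2-methyl-3-(4,4,5,5-tetramethyl-1,3,2-dioxaborolan-2-yl)prop-2-en-1-yl]oxy}silane | CC(C)(C)[Si](C)(C)OC/C(C)=C\B1OC(C)(C)C(C)(C)O1 | intermediate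
12 | tert-butyl{[(2Z,4R)-4-ethenyl-6-[(4-methoxyphenyl)methoxy]-2,4-dimethylhex-2-en-1-yl]oxy}dimethylsilane | COc1ccc(COCC[C@](C)(C=C)/C=C(/C)CO[Si](C)(C)C(C)(C)C)cc1 | intermediate
13 | (3R,4Z)-6-[(tert-butyldimethylsilyl)oxy]-3-ethenyl-3,5-dimethylhex-4-en-1-ol | OCC[C@](C)(C=C)/C=C(/C)CO[Si](C)(C)C(C)(C)C | intermediate
14 | (3R,4Z)-6-[(tert-butyldimethylsilyl)oxy]-3-ethenyl-3,5-dimethylhex-4-enal | O=CC[C@](C)(C=C)/C=C(/C)CO[Si](C)(C)C(C)(C)C | intermediate
15 | (2R)-2-methylbutanedioic acid | C[C@H](CC(=O)O)C(=O)O | starting material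
16 | (3R)-3-methyloxolane-2,5-dione | C[C@@H]1CC(=O)OC1=O | intermediate
17 | (4S)-4-benzyl-1,3-oxazolidin-2-one | O=C1OC[C@H](Cc2ccccc2)N1 | starting material
18 | lithium (4S)-4-benzyl-2-oxo-1,3-oxazolidin-3-ide | [Li+].O=C1OC[C@H](Cc2ccccc2)[N-]1 | intermediate (not isolated)
19 | (2R)-4-[(4S)-4-benzyl-2-oxo-1,3-oxazolidin-3-yl]-2-methyl-4-oxobutanoic acid | C[C@H](CC(=O)N1[C@@H](Cc2ccccc2)COC1=O)C(=O)O | intermediate
20 | methyl (2R)-4-[(4S)-4-benzyl-2-oxo-1,3-oxazolidin-3-yl]-2-methyl-4-oxobutanoate | COC(=O)[C@H](C)CC(=O)N1[C@@H](Cc2ccccc2)COC1=O | intermediate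
21 | dibutyl{[(1Z,3R)-1-[(4S)-4-benzyl-2-oxo-1,3-oxazolidin-3-yl]-4-methoxy-3-methyl-4-oxobut-1-en-1-yl]oxy}borane | CCCCB(CCCC)O/C(=C\[C@@H](C)C(=O)OC)N1[C@@H](Cc2ccccc2)COC1=O | intermediate (not isolated)
22 | methyl (2R,3S,4R,6R,7Z)-3-[(4S)-4-benzyl-2-oxo-1,3-oxazolidine-3-carbonyl]-9-[(tert-butyldimethylsilyl)oxy]-6-ethenyl-4-hydroxy-2,6,8-trimethylnon-7-enoate | COC(=O)[C@H](C)[C@H](C(=O)N1[C@@H](Cc2ccccc2)COC1=O)[C@H](O)C[C@](C)(C=C)/C=C(/C)CO[Si](C)(C)C(C)(C)C | intermediate
23 | methyl (2R,3S,4R,6R,7Z)-3-[(4S)-4-benzyl-2-oxo-1,3-oxazolidine-3-carbonyl]-9-[(tert-butyldimethylsilyl)oxy]-6-ethenyl-2,6,8-trimethyl-4-[(triethylsilyl)oxy]non-7-enoate | COC(=O)[C@H](C)[C@H](C(=O)N1[C@@H](Cc2ccccc2)COC1=O)[C@H](O[Si](CC)(CC)CC)C[C@](C)(C=C)/C=C(/C)CO[Si](C)(C)C(C)(C)C | intermediate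
24 | methyl (2R,3S,4R,6R,7Z)-9-[(tert-butyldimethylsilyl)oxy]-6-ethenyl-3-[(ethylsulfanyl)carbonyl]-2,6,8-trimethyl-4-[(triethylsilyl)oxy]non-7-enoate | COC(=O)[C@H](C)[C@H](C(=O)SCC)[C@H](O[Si](CC)(CC)CC)C[C@](C)(C=C)/C=C(/C)CO[Si](C)(C)C(C)(C)C | intermediate
25 | methyl (2R,3S,4R,6R,7Z)-9-[(tert-butyldimethylsilyl)oxy]-6-ethenyl-3-formyl-2,6,8-trimethyl-4-[(triethylsilyl)oxy]non-7-enoate (ene precursor) | O=C[C@@H]([C@@H](C)C(=O)OC)[C@H](O[Si](CC)(CC)CC)C[C@](C)(C=C)/C=C(/C)CO[Si](C)(C)C(C)(C)C | intermediate
26 | methyl (2R)-2-[(1R,2S,3S,4R,6R)-3-{3-[(tert-butyldimethylsilyl)oxy]prop-1-en-2-yl}-4-ethenyl-2-hydroxy-4-methyl-6-[(triethylsilyl)oxy]cyclohexyl]propanoate (ene product) | C=C[C@@]1(C)C[C@@H](O[Si](CC)(CC)CC)[C@H]([C@@H](C)C(=O)OC)[C@@H](O)[C@@H]1C(=C)CO[Si](C)(C)C(C)(C)C | intermediate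
27 | (3R,3aR,4R,6R,7S,7aS)-7-{3-[(tert-butyldimethylsilyl)oxy]prop-1-en-2-yl}-6-ethenyl-3,6-dimethyl-4-[(triethylsilyl)oxy]hexahydro-1-benzofuran-2(3H)-one | C=C[C@@]1(C)C[C@@H](O[Si](CC)(CC)CC)[C@H]2[C@@H](OC(=O)[C@@H]2C)[C@@H]1C(=C)CO[Si](C)(C)C(C)(C)C | intermediate
28 | (3R,3aS,4R,6R,7S,7aS)-7-{3-[(tert-butyldimethylsilyl)oxy]prop-1-en-2-yl}-6-ethenyl-4-hydroxy-3,6-dimethylhexahydro-1-benzofuran-2(3H)-one | C=C[C@@]1(C)C[C@@H](O)[C@H]2[C@@H](OC(=O)[C@@H]2C)[C@@H]1C(=C)CO[Si](C)(C)C(C)(C)C | intermediate
29 | methyl 2-[(4S)-2,2-dimethyl-1,3-dioxolan-4-yl]acetate | COC(=O)C[C@H]1COC(C)(C)O1 | starting material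
30 | methyl 3-(dimethylamino)-2-[(4S)-2,2-dimethyl-1,3-dioxolan-4-yl]propanoate (C2 epimers) | COC(=O)C(CN(C)C)[C@H]1COC(C)(C)O1 | intermediate
31 | 3-methoxy-2-[(4S)-2,2-dimethyl-1,3-dioxolan-4-yl]-N,N,N-trimethyl-3-oxopropan-1-aminium iodide | COC(=O)C(C[N+](C)(C)C)[C@H]1COC(C)(C)O1.[I-] | intermediate (not isolated)
32 | methyl 2-[(4S)-2,2-dimethyl-1,3-dioxolan-4-yl]prop-2-enoate | COC(=O)C(=C)[C@H]1COC(C)(C)O1 | intermediate
33 | 2-[(4S)-2,2-dimethyl-1,3-dioxolan-4-yl]prop-2-enoic acid | OC(=O)C(=C)[C@H]1COC(C)(C)O1 | intermediate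
34 | 2-[(4S)-2,2-dimethyl-1,3-dioxolan-4-yl]prop-2-enoic 2,4,6-trichlorobenzoic anhydride | C=C(C(=O)OC(=O)c1c(Cl)cc(Cl)cc1Cl)[C@H]1COC(C)(C)O1 | intermediate (not isolated)
35 | (3R,3aS,4R,6R,7S,7aS)-7-{3-[(tert-butyldimethylsilyl)oxy]prop-1-en-2-yl}-6-ethenyl-3,6-dimethyl-2-oxooctahydro-1-benzofuran-4-yl 2-[(4S)-2,2-dimethyl-1,3-dioxolan-4-yl]prop-2-enoate | C=C[C@@]1(C)C[C@@H](OC(=O)C(=C)[C@H]2COC(C)(C)O2)[C@H]3[C@@H](OC(=O)[C@@H]3C)[C@@H]1C(=C)CO[Si](C)(C)C(C)(C)C | intermediate
36 | (3R,3aS,4R,6R,7S,7aS)-6-ethenyl-7-(3-hydroxyprop-1-en-2-yl)-3,6-dimethyl-2-oxooctahydro-1-benzofuran-4-yl (3S)-3,4-dihydroxy-2-methylidenebutanoate (CNP0260337.1) | C=C[C@@]1(C)C[C@@H](OC(=O)C(=C)[C@H](O)CO)[C@H]2[C@@H](OC(=O)[C@@H]2C)[C@@H]1C(=C)CO | target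

## Step count and least certain steps

Total: 24 steps. Longest linear sequence: 15 steps (steps 1–3, 7–9, 13–19, 23, 24).

**Step 17 (key step).** The allylic silyloxy group lowers the nucleophilicity of the alkene and can divert a long-lived C4 cation: hydrogen loss from C15 (silyl enol ether), 1,2-hydride shift from C15, chloride capture, or methyl transfer from aluminium to the aldehyde may compete, and the β-silyloxy aldehyde may eliminate. The fallback removes the allylic oxygen from the ene component and adds it afterwards; it sets out from phosphate 6 and comes back at lactone 27. Phosphate 6 is coupled under the conditions of step 7 with commercial 2-methylprop-1-enylboronic pinacol ester F1 to give the isobutenyl diene F2. DDQ and Dess–Martin oxidation give alcohol F3 and aldehyde F4. The aldol, silylation, thiolate and Fukuyama sequence of steps 13–16 gives aldol adduct F5, triethylsilyl ether F6, thioester F7 and aldehyde F8. Me2AlCl cyclisation, now the exact citronellal-type case in which either methyl can deliver the hydrogen, gives isopropenyl cyclohexanol F9, and PPTS gives isopropenyl lactone F10. Allylic hydroxylation of the isopropenyl methyl with SeO2 (cat.) and t-BuOOH (Riley oxidation; the vinyl group has no allylic hydrogen, and any enal is returned with NaBH4/CeCl3) gives the C15 alcohol F11, and TBSCl with imidazole returns to 27.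

**Step 7.** The β,β-disubstituted Z-alkenylboronate is hindered: slow transfer to copper, competing SN2 substitution and insufficient face selection are all possible. The fallback builds C10 with a small nucleophile and adds the alkene later; it sets out from alcohol 5 and comes back at 12. Methyl chloroformate gives the allylic methyl carbonate F12. Copper-catalysed enantioselective SN2′ borylation with B2pin2 and the same ligand class gives the tertiary allylboronate F13. Matteson homologation (BrCH2Cl, n-BuLi, −78 °C) and NaOH/H2O2 oxidation give the neopentyl alcohol F14, and Dess–Martin oxidation gives the quaternary aldehyde F15. Still–Gennari olefination with methyl 2-[bis(2,2,2-trifluoroethoxy)phosphoryl]propanoate, KN(SiMe3)2 and 18-crown-6 gives the Z enoate F16. Reduction with i-Bu2AlH gives the Z allylic alcohol F17, and silylation returns to 12.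

**Step 13.** Two processes threaten: γ-lactonisation of O8 onto the C12 methyl ester before silylation, and eroded face selectivity if the C11 centre is mismatched with the auxiliary. The fallback blocks the acyl acceptor during C–C bond formation; it sets out from acid 19 and comes back at 23. Acid 19 is converted with tert-butyl 2,2,2-trichloroacetimidate and BF3·OEt2 (cat.) into the tert-butyl ester imide F18, which is inert to alkoxide attack. The same boron aldol with 14 gives the tert-butyl aldol adduct F19. Et3SiOTf/2,6-lutidine silylates O8, and Me3SiOTf/2,6-lutidine then cleaves the tert-butyl ester to the silyl ester, which gives the silylated acid F20 on work-up; Me3SiCHN2 returns to 23. If face selectivity is the problem, the titanium enolate of the 4-benzylthiazolidinethione imide (TiCl4, i-Pr2NEt; auxiliary of the handedness that delivers C7 and C8 as in F19) through a chelated transition state is the variant to test within this fallback.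

**Step 11.** The oxazolidinide may attack the hindered carbonyl to some extent and may enolise the anhydride, which would give a regioisomeric imide and erode C11. The fallback makes the differentiated succinate without ambiguity; it sets out from auxiliary 17 and comes back at 20. Acylation of 17 with propanoyl chloride gives the propanoyl imide F21. Alkylation of its sodium enolate (NaN(SiMe3)2, −78 °C) with tert-butyl bromoacetate gives the alkylated imide F22, with the (R) centre set by the auxiliary. MeOMgBr in MeOH gives the mixed diester F23, and CF3CO2H gives the mono-acid F24. Pivaloyl chloride/Et3N, then 17 and LiCl, returns to 20.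

**Step 20.** The β-alkoxy ester enolate may open the dioxolane by E1cB elimination before the Mannich addition. The fallback uses a β-alkoxide dianion, which cannot eliminate; it sets out from ester 29 and comes back at 32. Aqueous HCl converts 29 into the hydroxy lactone F25. Its dianion (LiN(i-Pr)2, 2.2 equiv, −78 °C; Fráter–Seebach conditions) reacts with CH2=NMe2+ I− to give the aminomethyl lactone F26. MeI and then NaHCO3 give the α-methylene hydroxy lactone F27, and 2,2-dimethoxypropane, MeOH and TsOH (cat.) open the lactone and trap the diol to return to 32.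

**Step 19.** The primary allylic tert-butyldimethylsilyl ether may be lost along with the hindered secondary triethylsilyl ether. The fallback replaces selective cleavage by selective protection; it sets out from 27 and comes back at 28. HF·pyridine in THF removes both silyl groups to give the diol lactone F28, and TBSCl (1.05 equiv) with imidazole at 0 °C silylates only the primary allylic hydroxyl to return to 28.

## Further compounds

F1 | step 17 | 4,4,5,5-tetramethyl-2-(2-methylprop-1-en-1-yl)-1,3,2-dioxaborolane | CC(C)=CB1OC(C)(C)C(C)(C)O1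
F2 | step 17 | 1-({[(3R)-3-ethenyl-3,5-dimethylhex-4-en-1-yl]oxy}methyl)-4-methoxybenzene | COc1ccc(COCC[C@](C)(C=C)C=C(C)C)cc1
F3 | step 17 | (3R)-3-ethenyl-3,5-dimethylhex-4-en-1-ol | OCC[C@](C)(C=C)C=C(C)C
F4 | step 17 | (3R)-3-ethenyl-3,5-dimethylhex-4-enal | O=CC[C@](C)(C=C)C=C(C)C
F5 | step 17 | methyl (2R,3S,4R,6R)-3-[(4S)-4-benzyl-2-oxo-1,3-oxazolidine-3-carbonyl]-6-ethenyl-4-hydroxy-2,6,8-trimethylnon-7-enoate | COC(=O)[C@H](C)[C@H](C(=O)N1[C@@H](Cc2ccccc2)COC1=O)[C@H](O)C[C@](C)(C=C)C=C(C)C
F6 | step 17 | methyl (2R,3S,4R,6R)-3-[(4S)-4-benzyl-2-oxo-1,3-oxazolidine-3-carbonyl]-6-ethenyl-2,6,8-trimethyl-4-[(triethylsilyl)oxy]non-7-enoate | COC(=O)[C@H](C)[C@H](C(=O)N1[C@@H](Cc2ccccc2)COC1=O)[C@H](O[Si](CC)(CC)CC)C[C@](C)(C=C)C=C(C)C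
F7 | step 17 | methyl (2R,3S,4R,6R)-6-ethenyl-3-[(ethylsulfanyl)carbonyl]-2,6,8-trimethyl-4-[(triethylsilyl)oxy]non-7-enoate | COC(=O)[C@H](C)[C@H](C(=O)SCC)[C@H](O[Si](CC)(CC)CC)C[C@](C)(C=C)C=C(C)C
F8 | step 17 | methyl (2R,3S,4R,6R)-6-ethenyl-3-formyl-2,6,8-trimethyl-4-[(triethylsilyl)oxy]non-7-enoate | O=C[C@@H]([C@@H](C)C(=O)OC)[C@H](O[Si](CC)(CC)CC)C[C@](C)(C=C)C=C(C)C
F9 | step 17 | methyl (2R)-2-[(1R,2S,3R,4R,6R)-4-ethenyl-2-hydroxy-4-methyl-3-(prop-1-en-2-yl)-6-[(triethylsilyl)oxy]cyclohexyl]propanoate | C=C[C@@]1(C)C[C@@H](O[Si](CC)(CC)CC)[C@H]([C@@H](C)C(=O)OC)[C@@H](O)[C@@H]1C(C)=C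
F10 | step 17 | (3R,3aR,4R,6R,7R,7aS)-6-ethenyl-3,6-dimethyl-7-(prop-1-en-2-yl)-4-[(triethylsilyl)oxy]hexahydro-1-benzofuran-2(3H)-one | C=C[C@@]1(C)C[C@@H](O[Si](CC)(CC)CC)[C@H]2[C@@H](OC(=O)[C@@H]2C)[C@@H]1C(C)=C
F11 | step 17 | (3R,3aR,4R,6R,7S,7aS)-6-ethenyl-7-(3-hydroxyprop-1-en-2-yl)-3,6-dimethyl-4-[(triethylsilyl)oxy]hexahydro-1-benzofuran-2(3H)-one | C=C[C@@]1(C)C[C@@H](O[Si](CC)(CC)CC)[C@H]2[C@@H](OC(=O)[C@@H]2C)[C@@H]1C(=C)CO
F12 | step 7 | (2E)-5-[(4-methoxyphenyl)methoxy]-3-methylpent-2-en-1-yl methyl carbonate | COC(=O)OC/C=C(\C)CCOCc1ccc(OC)cc1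
F13 | step 7 | 2-[(3S)-5-[(4-methoxyphenyl)methoxy]-3-methylpent-1-en-3-yl]-4,4,5,5-tetramethyl-1,3,2-dioxaborolane | COc1ccc(COCC[C@](C)(C=C)B2OC(C)(C)C(C)(C)O2)cc1
F14 | step 7 | (2R)-2-ethenyl-4-[(4-methoxyphenyl)methoxy]-2-methylbutan-1-ol | COc1ccc(COCC[C@](C)(C=C)CO)cc1
F15 | step 7 | (2R)-2-ethenyl-4-[(4-methoxyphenyl)methoxy]-2-methylbutanal | COc1ccc(COCC[C@](C)(C=C)C=O)cc1
F16 | step 7 | methyl (2Z,4R)-4-ethenyl-6-[(4-methoxyphenyl)methoxy]-2,4-dimethylhex-2-enoate | COc1ccc(COCC[C@](C)(C=C)/C=C(/C)C(=O)OC)cc1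
F17 | step 7 | (2Z,4R)-4-ethenyl-6-[(4-methoxyphenyl)methoxy]-2,4-dimethylhex-2-en-1-ol | COc1ccc(COCC[C@](C)(C=C)/C=C(/C)CO)cc1
F18 | step 13 | tert-butyl (2R)-4-[(4S)-4-benzyl-2-oxo-1,3-oxazolidin-3-yl]-2-methyl-4-oxobutanoate | CC(C)(C)OC(=O)[C@H](C)CC(=O)N1[C@@H](Cc2ccccc2)COC1=O
F19 | step 13 | tert-butyl (2R,3S,4R,6R,7Z)-3-[(4S)-4-benzyl-2-oxo-1,3-oxazolidine-3-carbonyl]-9-[(tert-butyldimethylsilyl)oxy]-6-ethenyl-4-hydroxy-2,6,8-trimethylnon-7-enoate | CC(C)(C)OC(=O)[C@H](C)[C@H](C(=O)N1[C@@H](Cc2ccccc2)COC1=O)[C@H](O)C[C@](C)(C=C)/C=C(/C)CO[Si](C)(C)C(C)(C)C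
F20 | step 13 | (2R,3S,4R,6R,7Z)-3-[(4S)-4-benzyl-2-oxo-1,3-oxazolidine-3-carbonyl]-9-[(tert-butyldimethylsilyl)oxy]-6-ethenyl-2,6,8-trimethyl-4-[(triethylsilyl)oxy]non-7-enoic acid | OC(=O)[C@H](C)[C@H](C(=O)N1[C@@H](Cc2ccccc2)COC1=O)[C@H](O[Si](CC)(CC)CC)C[C@](C)(C=C)/C=C(/C)CO[Si](C)(C)C(C)(C)C
F21 | step 11 | (4S)-4-benzyl-3-propanoyl-1,3-oxazolidin-2-one | CCC(=O)N1[C@@H](Cc2ccccc2)COC1=O
F22 | step 11 | tert-butyl (3R)-4-[(4S)-4-benzyl-2-oxo-1,3-oxazolidin-3-yl]-3-methyl-4-oxobutanoate | C[C@H](CC(=O)OC(C)(C)C)C(=O)N1[C@@H](Cc2ccccc2)COC1=O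
F23 | step 11 | 4-tert-butyl 1-methyl (2R)-2-methylbutanedioate | C[C@H](CC(=O)OC(C)(C)C)C(=O)OC
F24 | step 11 | (3R)-4-methoxy-3-methyl-4-oxobutanoic acid | C[C@H](CC(=O)O)C(=O)OC
F25 | step 20 | (4S)-4-hydroxyoxolan-2-one | O=C1C[C@H](O)CO1
F26 | step 20 | (4S)-3-[(dimethylamino)methyl]-4-hydroxyoxolan-2-one (C3 epimers) | O=C1C(CN(C)C)[C@H](O)CO1
F27 | step 20 | (4S)-4-hydroxy-3-methylideneoxolan-2-one | O=C1C(=C)[C@H](O)CO1
F28 | step 19 | (3R,3aS,4R,6R,7S,7aS)-6-ethenyl-4-hydroxy-7-(3-hydroxyprop-1-en-2-yl)-3,6-dimethylhexahydro-1-benzofuran-2(3H)-one | C=C[C@@]1(C)C[C@@H](O)[C@H]2[C@@H](OC(=O)[C@@H]2C)[C@@H]1C(=C)CO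
A1 | alternative 1 | (3E)-5-[(tert-butyldimethylsilyl)oxy]-2-methylidenehexa-3,5-dien-1-yl 2-methylprop-2-enoate | C=C(C)C(=O)OCC(=C)/C=C/C(=C)O[Si](C)(C)C(C)(C)C
A2 | alternative 1 | trans-fused bicyclic δ-lactone with C7 silyl enol ether and C4 exo-methylene | C[C@]12CCC(O[Si](C)(C)C(C)(C)C)=C[C@@H]1C(=C)COC2=O
A3 | alternative 2 | cis-fused 4-[(tert-butyldimethylsilyl)oxy]-8-{[(tert-butyldiphenylsilyl)oxy]methyl}-6-methylbicyclo[4.2.0]oct-7-en-2-one | C[C@@]12C=C(CO[Si](c3ccccc3)(c3ccccc3)C(C)(C)C)[C@@H]1C(=O)C[C@@H](O[Si](C)(C)C(C)(C)C)C2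
A4 | alternative 2 | cis-2-alkenyl-3-methyl-3-vinyl-5-silyloxycyclohexanone | C=C[C@@]1(C)C[C@H](O[Si](C)(C)C(C)(C)C)CC(=O)[C@H]1C(=C)CO[Si](c2ccccc2)(c2ccccc2)C(C)(C)C
A5 | alternative 3 | C6 aldehyde with (E)-2-methylenoate, 8-O-triethylsilyl, 15-O-tert-butyldimethylsilyl | O=C[C@H](C(=C)CO[Si](C)(C)C(C)(C)C)[C@@](C)(C=C)C[C@@H](O[Si](CC)(CC)CC)/C=C(\C)C(=O)OC
A6 | alternative 3 | 8-O-triethylsilyl-15-O-tert-butyldimethylsilyl bicyclic lactone core (identical with 27) | C=C[C@@]1(C)C[C@@H](O[Si](CC)(CC)CC)[C@H]2[C@@H](OC(=O)[C@@H]2C)[C@@H]1C(=C)CO[Si](C)(C)C(C)(C)C
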